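## Retrosynthetic overview

1. Locants: the dihydropyran ring is O1, C2 (stereocentre), C3, C4=C5, C6, and the side chain on C5 is C1' to C13'. The acrylic acid is unveiled last from a C2-ethynyl group (desilylation, then Markovnikov hydroxycarbonylation). Until then it travels as a bulky, radical-inert triisopropylsilylalkyne.
2. Key disconnection: the C2'(sp3)–C3'(sp2) bond. It is made by nickel-electrocatalytic decarboxylative alkenylation of the N-hydroxyphthalimide ester of the ring-bearing propanoic acid (C5–C1'H2–C2'H2–CO2H) with the (1E,5E)-C14 alkenyl iodide.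
3. Enabling feature: C2' is a primary CH2, insulated from the ring olefin C4=C5 by C1' and bonded directly to the vinylic CH C3'. It can therefore carry a CO2H handle. Its but-3-enyl radical has only one cyclisation open, 3-exo attack on ring carbon C5, which is reversible and degenerate because it merely exchanges C1' and C2'.
4. Ring fragment: the only ring (3,6-dihydro-2H-pyran) is closed before the key step, by Williamson union at O1–C6 and then ring-closing metathesis at C4=C5. C2 is set by asymmetric allylboration of a silylpropynal.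
5. Chain fragment: geranyl bromide is propargylated. Cp2ZrCl2-catalysed methylalumination and iodinolysis of the terminal alkyne then fix the E geometry of C3'=C4'.

Key step: step 9

Assumption: 3-(triisopropylsilyl)prop-2-ynal and (+)-B-allyldiisopinocampheylborane (1 M in pentane) are taken as purchasable; the aldehyde is otherwise one step from ethynyltriisopropylsilane, n-BuLi and DMF.

## Route

Step 1
Reactants: 1 3-(triisopropylsilyl)prop-2-ynal; 2 (+)-B-allyldiisopinocampheylborane
Product: 4 (3R)-1-(triisopropylsilyl)hex-5-en-1-yn-3-ol, via borinate ester 3 (not isolated)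
Conditions: Et2O, −78 °C; then 3 M NaOH, 30 % H2O2, 0 °C to rt
Reagents that add atoms: none
Why: Brown asymmetric allylboration runs through a closed chair transition state in which the isopinocampheyl groups derived from (−)-α-pinene expose one aldehyde face, the sense that gives (R)-1-phenylbut-3-en-1-ol from benzaldehyde, so C2 should be set as R (alkynyl, like phenyl, outranks the allyl CH2), and the alkaline peroxide work-up only cleaves the B–O and B–C bonds of 3.

Step 2
Reactants: 5 tert-butyl acetate; 6 3-chloro-2-(chloromethyl)prop-1-ene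
Product: 8 tert-butyl 4-(chloromethyl)pent-4-enoate, via lithium enolate 7 (not isolated)
Conditions: LiN(i-Pr)2, THF, −78 °C; then 6 (3 equiv), DMPU, −78 °C to 0 °C
Reagents that add atoms: none
Why: Enolate alkylation by SN2 attack of the stable lithium enolate of tert-butyl acetate on one of two equivalent allylic chlorides, with an excess of 6 to hold back a second alkylation.

Step 3
Reactants: 4 (3R)-1-(triisopropylsilyl)hex-5-en-1-yn-3-ol; 8 tert-butyl 4-(chloromethyl)pent-4-enoate
Product: 10 tert-butyl 4-({[(3R)-1-(triisopropylsilyl)hex-5-en-1-yn-3-yl]oxy}methyl)pent-4-enoate, via sodium alkoxide 9 (not isolated)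
Conditions: NaH, THF/DMF, 0 °C; then 8, n-Bu4NI (10 mol %), 0 °C to rt
Reagents that add atoms: none
Why: Williamson ether synthesis with iodide catalysis forms the O1–C6 bond at the primary allylic carbon of 8 without touching the C2–O bond, so the configuration is retained, and the tert-butyl ester and the silylalkyne tolerate the alkoxide.

Step 4
Reactants: 10 tert-butyl 4-({[(3R)-1-(triisopropylsilyl)hex-5-en-1-yn-3-yl]oxy}methyl)pent-4-enoate
Product: 11 tert-butyl 3-{(2R)-2-[(triisopropylsilyl)ethynyl]-3,6-dihydro-2H-pyran-5-yl}propanoate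
Conditions: second-generation Grubbs catalyst RuCl2(=CHPh)(PCy3)(SIMes) (5 mol %), CH2Cl2, 40 °C
Reagents that add atoms: none
Why: Ring-closing metathesis of the monosubstituted and the 1,1-disubstituted olefin closes the six-membered ring at C4=C5 with loss of ethene, while the shielded silylalkyne stays out because an enyne closure would need a four-membered ring.

Step 5
Reactants: 11 tert-butyl 3-{(2R)-2-[(triisopropylsilyl)ethynyl]-3,6-dihydro-2H-pyran-5-yl}propanoate
Product: 13 3-{(2R)-2-[(triisopropylsilyl)ethynyl]-3,6-dihydro-2H-pyran-5-yl}propanoic acid, via trimethylsilyl ester 12 (not isolated)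
Conditions: Me3SiOTf, 2,6-lutidine, CH2Cl2, 0 °C to rt; then aqueous citric acid work-up
Reagents that add atoms: none
Why: Silyl triflate-mediated cleavage of the tert-butyl ester (loss of 2-methylpropene) in the presence of a hindered base avoids the free strong acid that could protonate C4=C5 and lactonise the γ,δ-unsaturated acid, and the labile silyl ester 12 hydrolyses on work-up.

Step 6
Reactants: 13 3-{(2R)-2-[(triisopropylsilyl)ethynyl]-3,6-dihydro-2H-pyran-5-yl}propanoic acid
Product: 14 1,3-dioxoisoindolin-2-yl 3-{(2R)-2-[(triisopropylsilyl)ethynyl]-3,6-dihydro-2H-pyran-5-yl}propanoate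
Conditions: N-hydroxyphthalimide, N,N'-diisopropylcarbodiimide, DMAP (10 mol %), CH2Cl2, rt
Reagents that add atoms: N-hydroxyphthalimide, O=C1c2ccccc2C(=O)N1O
Why: Steglich-type carbodiimide esterification of a primary acid with N-hydroxyphthalimide installs the redox-active group under neutral conditions.

Step 7
Reactants: 15 1-(trimethylsilyl)prop-1-yne; 16 geranyl bromide
Product: 19 (5E)-6,10-dimethylundeca-5,9-dien-1-yne, via lithiated silylpropyne 17 (not isolated), via silylated enyne 18 (not isolated)
Conditions: n-BuLi, THF, −78 °C to −20 °C; then 16, −78 °C to rt; then K2CO3, MeOH, rt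
Reagents that add atoms: none
Why: Propargylation by SN2 attack of the CH2 terminus of lithiated 15 on the primary allylic bromide leaves the E olefin of the geranyl unit untouched, and carbonate-catalysed methanolysis then removes the C-silyl group.

Step 8
Reactants: 19 (5E)-6,10-dimethylundeca-5,9-dien-1-yne
Product: 21 (1E,5E)-1-iodo-2,6,10-trimethylundeca-1,5,9-triene, via alkenylalane 20 (not isolated)
Conditions: AlMe3 (2 equiv), Cp2ZrCl2 (0.25 equiv), CH2Cl2, 0 °C to rt; then I2, THF, −30 °C to 0 °C
Reagents that add atoms: trimethylaluminium, C[Al](C)C; iodine, II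
Why: Negishi carboalumination adds Me–Al syn across the terminal alkyne with aluminium on the terminal carbon cis to the new methyl group, and iodinolysis of the C–Al bond with retention should give the E iodide, the isolated trisubstituted olefins being inert.

Step 9
Reactants: 14 1,3-dioxoisoindolin-2-yl 3-{(2R)-2-[(triisopropylsilyl)ethynyl]-3,6-dihydro-2H-pyran-5-yl}propanoate; 21 (1E,5E)-1-iodo-2,6,10-trimethylundeca-1,5,9-triene (1.5 equiv)
Product: 22 (2R)-2-[(triisopropylsilyl)ethynyl]-5-[(3E,7E)-4,8,12-trimethyltrideca-3,7,11-trien-1-yl]-3,6-dihydro-2H-pyran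
Conditions: NiCl2·6H2O (10 mol %), 2,2'-bipyridine (10 mol %), AgNO3 (0.3 equiv), LiCl, DMF, Mg anode, reticulated vitreous carbon cathode, undivided cell, constant current, about 2.5 F/mol, rt
Reagents that add atoms: none
Why: Cathodic reduction gives low-valent (bipyridine)nickel, which adds oxidatively to the C–I bond of 21 with retention of the E geometry; single-electron transfer to the phthalimide ester 14 (at nickel or at the silver-nanoparticle-coated cathode) releases phthalimide anion, CO2 and the primary C2' radical, which is captured by the alkenylnickel species, and reductive elimination from trivalent nickel forms the C2'(sp3)–C3'(sp2) bond while the Mg anode is consumed. The closest known reaction type is the nickel-electrocatalytic decarboxylative alkenylation of redox-active esters with alkenyl iodides on silver-modified cathodes, which is established for building 1,5-polyenes from esters of γ,δ-unsaturated acids and (E)-2-methyl-1-iodoalk-1-enes, the very pairing used here. No ring is closed and no stereocentre is formed: C2 lies five bonds from the radical centre and is untouched, and the C3'=C4' olefin takes its E geometry from 21 because the alkenyl–nickel bond is configurationally stable. The step needs cross-coupling to outrun cyclisation, hydrogen transfer and conjugate addition of the radical, and the substrate secures this: 3-exo attack on C5 is reversible and degenerate (it only exchanges C1' and C2'), 1,5-hydrogen transfer from C3 is excluded because C1' and C3 are trans across C4=C5, and the acrylic acid, an avid radical acceptor, is present only as the shielded silylalkyne. In this one operation 14 of the 24 carbons are attached and the full triene side chain with both E olefins is put in place without a stoichiometric organometallic reagent or a redox adjustment, so two fragments of modest size give the whole skeleton save the carboxyl carbon.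

Step 10
Reactants: 22 (2R)-2-[(triisopropylsilyl)ethynyl]-5-[(3E,7E)-4,8,12-trimethyltrideca-3,7,11-trien-1-yl]-3,6-dihydro-2H-pyran
Product: 23 (2R)-2-ethynyl-5-[(3E,7E)-4,8,12-trimethyltrideca-3,7,11-trien-1-yl]-3,6-dihydro-2H-pyran
Conditions: n-Bu4NF, THF, 0 °C to rt
Reagents that add atoms: none
Why: Fluoride-induced protodesilylation of the alkynylsilane, driven by the Si–F bond, leaves the ether, the stereocentre and the four olefins untouched.

Step 11
Reactants: 23 (2R)-2-ethynyl-5-[(3E,7E)-4,8,12-trimethyltrideca-3,7,11-trien-1-yl]-3,6-dihydro-2H-pyran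
Product: 24 2-{(2R)-5-[(3E,7E)-4,8,12-trimethyltrideca-3,7,11-trien-1-yl]-3,6-dihydro-2H-pyran-2-yl}prop-2-enoic acid
Conditions: Pd(OAc)2 (2 mol %), 2-(diphenylphosphino)pyridine (20 mol %), MeSO3H (10 mol %), CO (20 bar), H2O (10 equiv), THF, 50 °C
Reagents that add atoms: carbon monoxide, [C-]#[O+]; water, O
Why: Reppe-type palladium-catalysed hydroxycarbonylation with the P,N ligand attaches the carboxyl carbon to the internal alkyne carbon (Markovnikov, branched acrylic acid), the terminal alkyne reacts far faster than the trisubstituted olefins, the acid co-catalyst is buffered by the excess pyridylphosphine, and the C2 stereocentre is not involved.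

## Compound list

1 | 3-(triisopropylsilyl)prop-2-ynal | O=CC#C[Si](C(C)C)(C(C)C)C(C)C | starting material
2 | (+)-B-allyldiisopinocampheylborane, isopinocampheyl groups from (−)-α-pinene | C=CCB([C@H]1C[C@H]2C[C@@H]([C@@H]1C)C2(C)C)[C@H]1C[C@H]2C[C@@H]([C@@H]1C)C2(C)C | starting material
3 | diisopinocampheylborinate ester of 4 | C=CC[C@@H](OB([C@H]1C[C@H]2C[C@@H]([C@@H]1C)C2(C)C)[C@H]1C[C@H]2C[C@@H]([C@@H]1C)C2(C)C)C#C[Si](C(C)C)(C(C)C)C(C)C | intermediate
4 | (3R)-1-(triisopropylsilyl)hex-5-en-1-yn-3-ol | C=CC[C@@H](O)C#C[Si](C(C)C)(C(C)C)C(C)C | intermediate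
5 | tert-butyl acetate | CC(=O)OC(C)(C)C | starting material
6 | 3-chloro-2-(chloromethyl)prop-1-ene | C=C(CCl)CCl | starting material
7 | lithium enolate of tert-butyl acetate | [Li]OC(=C)OC(C)(C)C | intermediate
8 | tert-butyl 4-(chloromethyl)pent-4-enoate | C=C(CCl)CCC(=O)OC(C)(C)C | intermediate
9 | sodium alkoxide of 4 | C=CC[C@@H]([O-])C#C[Si](C(C)C)(C(C)C)C(C)C.[Na+] | intermediate
10 | tert-butyl 4-({[(3R)-1-(triisopropylsilyl)hex-5-en-1-yn-3-yl]oxy}methyl)pent-4-enoate | C=CC[C@@H](OCC(=C)CCC(=O)OC(C)(C)C)C#C[Si](C(C)C)(C(C)C)C(C)C | intermediate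
11 | tert-butyl 3-{(2R)-2-[(triisopropylsilyl)ethynyl]-3,6-dihydro-2H-pyran-5-yl}propanoate | CC(C)[Si](C(C)C)(C(C)C)C#C[C@H]1CC=C(CCC(=O)OC(C)(C)C)CO1 | intermediate
12 | trimethylsilyl ester of 13 | CC(C)[Si](C(C)C)(C(C)C)C#C[C@H]1CC=C(CCC(=O)O[Si](C)(C)C)CO1 | intermediate
13 | 3-{(2R)-2-[(triisopropylsilyl)ethynyl]-3,6-dihydro-2H-pyran-5-yl}propanoic acid | CC(C)[Si](C(C)C)(C(C)C)C#C[C@H]1CC=C(CCC(=O)O)CO1 | intermediate
14 | 1,3-dioxoisoindolin-2-yl 3-{(2R)-2-[(triisopropylsilyl)ethynyl]-3,6-dihydro-2H-pyran-5-yl}propanoate | CC(C)[Si](C(C)C)(C(C)C)C#C[C@H]1CC=C(CCC(=O)ON2C(=O)c3ccccc3C2=O)CO1 | intermediate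
15 | 1-(trimethylsilyl)prop-1-yne | CC#C[Si](C)(C)C | starting material
16 | geranyl bromide, (2E)-1-bromo-3,7-dimethylocta-2,6-diene | CC(C)=CCC/C(C)=C/CBr | starting material
17 | 3-lithio-1-(trimethylsilyl)prop-1-yne | [Li]CC#C[Si](C)(C)C | intermediate
18 | [(5E)-6,10-dimethylundeca-5,9-dien-1-yn-1-yl]trimethylsilane | C[Si](C)(C)C#CCC/C=C(\C)CCC=C(C)C | intermediate
19 | (5E)-6,10-dimethylundeca-5,9-dien-1-yne | C#CCC/C=C(\C)CCC=C(C)C | intermediate
20 | dimethyl[(1E,5E)-2,6,10-trimethylundeca-1,5,9-trien-1-yl]alane | C[Al](C)/C=C(\C)CC/C=C(\C)CCC=C(C)C | intermediate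
21 | (1E,5E)-1-iodo-2,6,10-trimethylundeca-1,5,9-triene | I/C=C(\C)CC/C=C(\C)CCC=C(C)C | intermediate
22 | (2R)-2-[(triisopropylsilyl)ethynyl]-5-[(3E,7E)-4,8,12-trimethyltrideca-3,7,11-trien-1-yl]-3,6-dihydro-2H-pyran | CC(C)[Si](C(C)C)(C(C)C)C#C[C@H]1CC=C(CC/C=C(\C)CC/C=C(\C)CCC=C(C)C)CO1 | intermediate
23 | (2R)-2-ethynyl-5-[(3E,7E)-4,8,12-trimethyltrideca-3,7,11-trien-1-yl]-3,6-dihydro-2H-pyran | C#C[C@H]1CC=C(CC/C=C(\C)CC/C=C(\C)CCC=C(C)C)CO1 | intermediate
24 | 2-{(2R)-5-[(3E,7E)-4,8,12-trimethyltrideca-3,7,11-trien-1-yl]-3,6-dihydro-2H-pyran-2-yl}prop-2-enoic acid | C=C(C(=O)O)[C@H]1CC=C(CC/C=C(\C)CC/C=C(\C)CCC=C(C)C)CO1 | target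

## Step count and risks

Total step count: 11.
Longest linear sequence: 8 (steps 1, 3, 4, 5, 6, 9, 10, 11).

**Risk 1 (step 9).**
- What may go wrong: the redox-active ester may be reduced at the cathode faster than the alkenylnickel species can intercept the radical. Hydrogen abstraction from the solvent and radical dimerisation would then drain the ring fragment. Some loss of olefin geometry at nickel is also conceivable.
- Fallback: it replaces the radical coupling by two-electron boron chemistry, sets out from 4 and comes back at 22. Alcohol 4 would be O-alkylated with propargyl bromide (NaH, THF) to the propargyl ether (3R)-3-(prop-2-yn-1-yloxy)-1-(triisopropylsilyl)hex-5-en-1-yne F1. Ring-closing enyne metathesis (second-generation Grubbs catalyst RuCl2(=CHPh)(PCy3)(SIMes), ethene atmosphere, CH2Cl2) should close the same dihydropyran and leave a vinyl group on C5 in the diene (2R)-5-ethenyl-2-[(triisopropylsilyl)ethynyl]-3,6-dihydro-2H-pyran F2. 9-BBN-H should add only to that monosubstituted vinyl group to give the B-alkylborane 9-(2-{(2R)-2-[(triisopropylsilyl)ethynyl]-3,6-dihydro-2H-pyran-5-yl}ethyl)-9-borabicyclo[3.3.1]nonane F3. A B-alkyl Suzuki–Miyaura coupling with 21 (PdCl2(dppf), AsPh3, Cs2CO3, DMF/THF/H2O, rt) then forms the same C2'–C3' bond and gives 22.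

**Risk 2 (step 11).**
- What may go wrong: regiochemical leakage towards the linear acid, β-alkoxide elimination from an internal vinylpalladium species with ring opening, palladium hydride-induced olefin migration, or acid-triggered polyene cyclisation.
- Fallback: it separates regiocontrol from carboxylation, sets out from 23 and comes back at 24. Hydrostannation catalysed by Mo(CO)3(CNt-Bu)3 (Bu3SnH, hydroquinone, THF, 55 °C) is α-selective for propargylic ethers and should give the internal stannane tributyl(1-{(2R)-5-[(3E,7E)-4,8,12-trimethyltrideca-3,7,11-trien-1-yl]-3,6-dihydro-2H-pyran-2-yl}ethenyl)stannane F4. Tin–lithium exchange (n-BuLi, THF, −78 °C) gives the vinyllithium F5. Quenching with CO2 gives the lithium carboxylate of the target F6, and mild acidification gives 24.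

**Risk 3 (step 1).**
- What may go wrong: poor facial discrimination, because the slim, rod-like alkynyl substituent is weakly differentiated in the chair transition state. Removal of the terpene alcohol may also be laborious.
- Fallback: it sets the stereocentre by reduction instead of C–C bond formation, sets out from 1 and comes back at 4. Addition of CH2=CHCH2MgBr (THF, −78 °C) gives the racemic alcohol 1-(triisopropylsilyl)hex-5-en-1-yn-3-ol F7. Dess–Martin periodinane buffered with NaHCO3 (CH2Cl2, 0 °C) gives the ynone 1-(triisopropylsilyl)hex-5-en-1-yn-3-one F8, which is kept cold and base-free so that the β,γ-olefin does not move into conjugation. Noyori asymmetric transfer hydrogenation with the base-free complex Ru[(R,R)-TsDPEN](p-cymene) in i-PrOH at rt should deliver the R alcohol 4.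

## Further compounds

F1 | step 9 | (3R)-3-(prop-2-yn-1-yloxy)-1-(triisopropylsilyl)hex-5-en-1-yne | C=CC[C@@H](OCC#C)C#C[Si](C(C)C)(C(C)C)C(C)C
F2 | step 9 | (2R)-5-ethenyl-2-[(triisopropylsilyl)ethynyl]-3,6-dihydro-2H-pyran | CC(C)[Si](C(C)C)(C(C)C)C#C[C@H]1CC=C(C=C)CO1
F3 | step 9 | 9-(2-{(2R)-2-[(triisopropylsilyl)ethynyl]-3,6-dihydro-2H-pyran-5-yl}ethyl)-9-borabicyclo[3.3.1]nonane | CC(C)[Si](C(C)C)(C(C)C)C#C[C@H]1CC=C(CCB2C3CCCC2CCC3)CO1
F4 | step 11 | tributyl(1-{(2R)-5-[(3E,7E)-4,8,12-trimethyltrideca-3,7,11-trien-1-yl]-3,6-dihydro-2H-pyran-2-yl}ethenyl)stannane | C=C([Sn](CCCC)(CCCC)CCCC)[C@H]1CC=C(CC/C=C(\C)CC/C=C(\C)CCC=C(C)C)CO1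
F5 | step 11 | vinyllithium from F4 | [Li]C(=C)[C@H]1CC=C(CC/C=C(\C)CC/C=C(\C)CCC=C(C)C)CO1
F6 | step 11 | lithium carboxylate of the target | C=C(C(=O)[O-])[C@H]1CC=C(CC/C=C(\C)CC/C=C(\C)CCC=C(C)C)CO1.[Li+]
F7 | step 1 | racemic 1-(triisopropylsilyl)hex-5-en-1-yn-3-ol | C=CCC(O)C#C[Si](C(C)C)(C(C)C)C(C)C
F8 | step 1 | 1-(triisopropylsilyl)hex-5-en-1-yn-3-one | C=CCC(=O)C#C[Si](C(C)C)(C(C)C)C(C)C
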